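## Retrosynthetic overview

1. The oxazolidine and pyrrolidine rings come off last: the target is opened to a tricyclic C3 vinylogous acid with a free C4 tertiary alcohol plus 4,4-diethoxybutan-1-amine (C3–N condensation, then N,O-acetal closure).
2. Ring B is opened at C8a–C9: Friedel–Crafts acylation of a symmetric 3,5-dimethoxyphenyl ring by a CH2CO2H arm on C10a, followed by chelation-directed 8-O-demethylation.
3. Ring A is opened at C10a=C4a and C2–C3: a [3+3] annulation (aldol/lactonisation, then Dieckmann) of methyl 5-methoxy-4-oxopentanoate onto an α-hydroxy-β-keto ester.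
4. Key bond C4a–C4: a carbene-catalysed enantioselective crossed benzoin, in which the acyl anion equivalent of 3,5-dimethoxybenzaldehyde adds to the ketone of methyl pyruvate, joining two electrophilic carbonyl carbons and setting C4 (R) in the first step.
5. Ring order: C (purchased), then A, then B, then oxazolidine and pyrrolidine together.

Assumption: atoms carry phenanthrene numbering (C1 to C10a); the 9-oxo-10H tautomer of the target SMILES is taken as the stable form, and 13, 14 and 16 are drawn the same way (their 9-hydroxy tautomers would converge on the same product).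

## Route

Step 1
Reactants: 1 3,5-dimethoxybenzaldehyde; 2 methyl pyruvate
Product: 3 methyl (2R)-3-(3,5-dimethoxyphenyl)-2-hydroxy-2-methyl-3-oxopropanoate
Conditions: (5aR,10bS)-5a,10b-dihydro-2-(pentafluorophenyl)-4H,6H-indeno[2,1-b][1,2,4]triazolo[4,3-d][1,4]oxazin-2-ium tetrafluoroborate (10 mol %), i-Pr2NEt (10 mol %), 2 (2 equiv, slow addition), CH2Cl2, 4 Å MS, 0 °C
Reagents that add atoms: none
Why: Crossed aldehyde–α-keto ester benzoin reaction under N-heterocyclic carbene catalysis, in which the carbene turns the aldehyde carbon of 1 into a catalyst-bound acyl anion equivalent that adds to the more electrophilic ketone of 2 faster than to a second aldehyde, while the aminoindanol backbone shields one face of that ketone so that the tertiary carbinol C4 forms as the R enantiomer (the mirror-image catalyst is used if the sense of induction proves opposite).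

Step 2
Reactants: 4 methyl 3-iodopropanoate; 5 methoxyacetyl chloride
Product: 7 methyl 5-methoxy-4-oxopentanoate, via zinc homoenolate 6 (not isolated)
Conditions: Zn dust (1.5 equiv, activated by Me3SiCl 3 mol %), THF, 35 °C; then 5 (0.9 equiv), Pd(PPh3)4 (3 mol %), 0 °C to rt
Reagents that add atoms: none
Why: Zinc inserts into the C–I bond to give the ester homoenolate 6, whose carbon–zinc bond is acylated by the acid chloride under palladium catalysis (Negishi acylation, the Tamaru–Yoshida γ-keto ester synthesis) without touching the ester.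

Step 3
Reactants: 3 methyl (2R)-3-(3,5-dimethoxyphenyl)-2-hydroxy-2-methyl-3-oxopropanoate; 7 methyl 5-methoxy-4-oxopentanoate
Product: 11 [(3R)-2-(3,5-dimethoxyphenyl)-3,4-dihydroxy-5-methoxy-3-methyl-6-oxocyclohexa-1,4-dien-1-yl]acetic acid, via lithium enolate 8 (not isolated), via aldol lactone 9 (not isolated), via seco acid 10 (not isolated)
Conditions: 7 (1.3 equiv), LiN(SiMe3)2 (1.3 equiv), THF, −78 °C; add 3 pretreated with LiN(SiMe3)2 (1.05 equiv), −78 to 0 °C; then LiN(SiMe3)2 (2.5 equiv), 0 °C to rt; 1 M HCl
Reagents that add atoms: none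
Why: Proposed new method: a one-pot [3+3] annulation in which kinetic enolate 8 (deprotonation on the side away from the methoxy group) adds to the chelated ketone of 3 and the aldolate is trapped as γ-lactone 9 as in a Stobbe condensation, more base opens 9 by E1cB elimination to enone carboxylate 10, and the methoxy-bearing enolate then closes ring A by Dieckmann condensation onto the methyl ester, the irreversible diketonate formation draining the equilibrating lactone and E/Z enone isomers; the closest known reactions are the Stobbe condensation and the Dieckmann cyclisation, and the quaternary C4 centre cannot enolise so it is carried through unchanged.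

Step 4
Reactants: 11 [(3R)-2-(3,5-dimethoxyphenyl)-3,4-dihydroxy-5-methoxy-3-methyl-6-oxocyclohexa-1,4-dien-1-yl]acetic acid
Product: 13 (4R)-3,4-dihydroxy-2,6,8-trimethoxy-4-methyl-4,10-dihydrophenanthrene-1,9-dione, via mixed anhydride 12 (not isolated)
Conditions: (CF3CO)2O (2.5 equiv), CH2Cl2, 0 °C to rt; aq. NaHCO3/MeOH work-up
Reagents that add atoms: none
Why: Intramolecular Friedel–Crafts acylation in which mixed anhydride 12 attacks the ring C position ortho to one methoxy and para to the other (the two ortho sites of the 3,5-dimethoxyphenyl group are equivalent), closing six-membered ring B, with the basic methanolic work-up cleaving any O-trifluoroacetates.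

Step 5
Reactants: 13 (4R)-3,4-dihydroxy-2,6,8-trimethoxy-4-methyl-4,10-dihydrophenanthrene-1,9-dione
Product: 14 (4R)-3,4,8-trihydroxy-2,6-dimethoxy-4-methyl-4,10-dihydrophenanthrene-1,9-dione
Conditions: BCl3 (3 equiv), CH2Cl2, −78 to −20 °C; then MeOH, aq. NaHCO3
Reagents that add atoms: none
Why: Chelation-directed aryl methyl ether cleavage in which boron bound to the C9 carbonyl oxygen activates only the peri 8-methoxy group through a six-membered chelate, so the 6-methoxy group and the 2-methoxy enol ether survive at low temperature.

Step 6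
Reactants: 14 (4R)-3,4,8-trihydroxy-2,6-dimethoxy-4-methyl-4,10-dihydrophenanthrene-1,9-dione; 15 4,4-diethoxybutan-1-amine
Product: 17 CNP0528850.1 (target), via enaminone acetal 16 (not isolated)
Conditions: 15 (1.2 equiv), AcOH (20 mol %), EtOH, 50 °C; evaporate; then CF3CO2H (2 equiv), CH2Cl2, 0 °C to rt
Reagents that add atoms: none
Why: Amine–vinylogous acid condensation gives C3 enaminone 16, acid then ionises the acetal, nitrogen closes the pyrrolidine, and the resulting iminium is captured by the adjacent C4 hydroxyl (N,O-acetal formation), a closure open only to the C3 regioisomer and reversible, so that the aminal carbon settles as S with its hydrogen syn to the C4 methyl group while C4 (R) is untouched.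

## Compound list

1 | 3,5-dimethoxybenzaldehyde | O=Cc1cc(OC)cc(OC)c1 | starting material
2 | methyl pyruvate | CC(=O)C(=O)OC | starting material
3 | methyl (2R)-3-(3,5-dimethoxyphenyl)-2-hydroxy-2-methyl-3-oxopropanoate | COC(=O)[C@](C)(O)C(=O)c1cc(OC)cc(OC)c1 | intermediate
4 | methyl 3-iodopropanoate | COC(=O)CCI | starting material
5 | methoxyacetyl chloride | COCC(=O)Cl | starting material
6 | iodo(3-methoxy-3-oxopropyl)zinc (zinc homoenolate) | COC(=O)CC[Zn]I | intermediate
7 | methyl 5-methoxy-4-oxopentanoate | COCC(=O)CCC(=O)OC | intermediate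
8 | lithium 1,5-dimethoxy-5-oxopent-2-en-2-olate (kinetic enolate of 7) | COCC(O[Li])=CCC(=O)OC | intermediate
9 | methyl (2R)-2-[2-(3,5-dimethoxyphenyl)-3-(methoxyacetyl)-5-oxooxolan-2-yl]-2-hydroxypropanoate (mixture at the two lactone ring centres) | COCC(=O)C1CC(=O)OC1(c2cc(OC)cc(OC)c2)[C@@](C)(O)C(=O)OC | intermediate
10 | (3Z,5R)-4-(3,5-dimethoxyphenyl)-5-hydroxy-6-methoxy-3-(methoxyacetyl)-5-methyl-6-oxohex-3-enoic acid (reactive Z isomer shown; E/Z equilibrate) | COCC(=O)/C(CC(=O)O)=C(/c1cc(OC)cc(OC)c1)[C@@](C)(O)C(=O)OC | intermediate
11 | [(3R)-2-(3,5-dimethoxyphenyl)-3,4-dihydroxy-5-methoxy-3-methyl-6-oxocyclohexa-1,4-dien-1-yl]acetic acid | COC1=C(O)[C@](C)(O)C(c2cc(OC)cc(OC)c2)=C(CC(=O)O)C1=O | intermediate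
12 | mixed anhydride of 11 with trifluoroacetic acid | COC1=C(O)[C@](C)(O)C(c2cc(OC)cc(OC)c2)=C(CC(=O)OC(=O)C(F)(F)F)C1=O | intermediate
13 | (4R)-3,4-dihydroxy-2,6,8-trimethoxy-4-methyl-4,10-dihydrophenanthrene-1,9-dione | COC1=C(O)[C@](C)(O)C2=C(CC(=O)c3c(OC)cc(OC)cc32)C1=O | intermediate
14 | (4R)-3,4,8-trihydroxy-2,6-dimethoxy-4-methyl-4,10-dihydrophenanthrene-1,9-dione | COC1=C(O)[C@](C)(O)C2=C(CC(=O)c3c(O)cc(OC)cc32)C1=O | intermediate
15 | 4,4-diethoxybutan-1-amine | NCCCC(OCC)OCC | starting material
16 | (4R)-3-[(4,4-diethoxybutyl)amino]-4,8-dihydroxy-2,6-dimethoxy-4-methyl-4,10-dihydrophenanthrene-1,9-dione | COC1=C(NCCCC(OCC)OCC)[C@](C)(O)C2=C(CC(=O)c3c(O)cc(OC)cc32)C1=O | intermediate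
17 | CNP0528850.1: (4R)-8-hydroxy-2,6-dimethoxy-4-methyl-4,10-dihydrophenanthrene-1,9-dione in which N on C3 and O on C4 are joined through a butane-1,1,4-triyl unit (pyrrolidine fused to oxazolidine; aminal carbon S, its H syn to the C4 methyl) | COC1=C2N3CCC[C@@H]3O[C@]2(C)C2=C(CC(=O)c3c(O)cc(OC)cc32)C1=O | target

## Step count

Total steps: 6. Longest linear sequence: 5 steps (1 → 3 → 11 → 13 → 14 → 17); step 2 is a one-step side branch.

## Three steps most likely to fail, with fallbacks

**Step 1 (crossed benzoin).** The aromatic aldehyde may homo-couple, methyl pyruvate may enolise and self-condense, and the enantioselectivity with an aryl aldehyde donor is not documented. The fallback sets out from 1 and 2 and gives up catalyst control. The coupling is run with the small achiral precatalyst 6,7-dihydro-2-(pentafluorophenyl)-5H-pyrrolo[2,1-c][1,2,4]triazol-2-ium tetrafluoroborate and K2CO3 in THF, which gives racemic methyl 3-(3,5-dimethoxyphenyl)-2-hydroxy-2-methyl-3-oxopropanoate F1. This is resolved by preparative supercritical-fluid chromatography on an amylose carbamate phase. The R enantiomer is compound 3, where the route is rejoined.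

**Step 3 (one-pot annulation).** The enolate may form on the wrong side, the aldol may revert before lactonisation, and the E isomer of 10 cannot close ring A. The fallback sets out from lactone 9, isolated by quenching the first stage at 0 °C with NH4Cl. DBU in CH2Cl2 opens 9 to seco acid 10 as an E/Z mixture. Treatment with (CF3CO)2O gives the mixed anhydride of 10 with trifluoroacetic acid F2. Under these acidic conditions E and Z interconvert through relactonisation, and the Z form closes ring B first by Friedel–Crafts acylation. After tautomerisation this gives methyl (2R)-2-hydroxy-2-[4-hydroxy-5,7-dimethoxy-2-(methoxyacetyl)naphthalen-1-yl]propanoate F3. Ring B now fixes the geometry, and LiN(SiMe3)2 (4 equiv) in THF closes ring A by Dieckmann condensation. The route is rejoined at 13.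

**Step 6 (amine condensation and aminal closure).** The amine may condense at C1 or C9 instead of C3, and the aminal may form as an epimer mixture. The fallback sets out from 14. 2-Methoxypropene with pyridinium p-toluenesulfonate gives the isopropylidene ketal bridging the C3 enol oxygen and the C4 hydroxyl of 14 F4. This locks ring A as a C3 vinylogous ester, so 15 can only enter by conjugate addition–elimination at C3, expelling the ketal oxygen and losing acetone. The product is 16, where the route is rejoined; the CF3CO2H closure follows as before, and a minor aminal epimer is re-equilibrated in the same acid.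

## Further compounds

F1 | step 1 | methyl (2RS)-3-(3,5-dimethoxyphenyl)-2-hydroxy-2-methyl-3-oxopropanoate (racemate) | COC(=O)C(C)(O)C(=O)c1cc(OC)cc(OC)c1
F2 | step 3 | mixed anhydride of (3Z,5R)-4-(3,5-dimethoxyphenyl)-5-hydroxy-6-methoxy-3-(methoxyacetyl)-5-methyl-6-oxohex-3-enoic acid with trifluoroacetic acid | COCC(=O)/C(CC(=O)OC(=O)C(F)(F)F)=C(/c1cc(OC)cc(OC)c1)[C@@](C)(O)C(=O)OC
F3 | step 3 | methyl (2R)-2-hydroxy-2-[4-hydroxy-5,7-dimethoxy-2-(methoxyacetyl)naphthalen-1-yl]propanoate | COCC(=O)c1cc(O)c2c(OC)cc(OC)cc2c1[C@@](C)(O)C(=O)OC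
F4 | step 6 | isopropylidene ketal of 14 bridging the C3 enol oxygen and the C4 oxygen (C4 R) | COC1=C2OC(C)(C)O[C@]2(C)C2=C(CC(=O)c3c(O)cc(OC)cc32)C1=O
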